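## Retrosynthetic overview

- Locants: lactone O1, C2(=O), C3=C4, C5H2, C6; side chain C1'–C15' with hydroxyls on C2', C4', C6'.
- Enabling feature: O1–C6 and HO–C2' are 1,3-anti across C1'H2, and C6 is joined through C5H2 to the sp2 carbon C4. A temporary O2'–C4 bond therefore maps O2', C4, C5, C6, C1', C2' onto an all-cis 2,4,6-trisubstituted oxane.
- Key disconnection: C4–C5, made by a three-component Prins cyclization (homoallylic alcohol + ClCH2CHO + CF3CO2H) that closes this temporary oxane and sets C6 from C2'. The O2'–C4 bond, absent from the target, is then cut by NaNH2 fragmentation, which unmasks HO–C2' and a C3≡C4 alkyne.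
- Ring order: temporary oxane closed (step 7) and opened (step 8); the dihydropyranone, the only ring of the target, is formed last (step 10) after carboxylation (C2 from CO2) and Lindlar reduction; debenzylation ends the route.
- Side chain: Noyori hydrogenation (C6'), Claisen extension and syn reduction (C4'), chelation-controlled allylation (C2', anti).

Key step: step 7

Remark: chloroacetaldehyde is sold as an aqueous solution and as its dimethyl acetal; it is assumed to be used as the anhydrous monomer freshly obtained from either, which is a purification and not a synthetic step.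

## Route

Step 1
Reactants: 1 methyl 3-oxododecanoate
Product: 2 methyl (R)-3-hydroxydodecanoate
Conditions: H2 (50 atm), RuCl2[(R)-BINAP] (0.2 mol%), MeOH, 50 °C
Reagents that add atoms: none
Why: Noyori asymmetric hydrogenation of a β-keto ester, in which the ester-chelated ketone is reduced inside the chiral pocket of the (R)-BINAP ruthenium hydride and should give the (R)-carbinol that becomes C6'.

Step 2
Reactants: 2 methyl (R)-3-hydroxydodecanoate; 3 tert-butyl acetate
Product: 4 tert-butyl (R)-5-hydroxy-3-oxotetradecanoate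
Conditions: 3 (4 equiv), LiN(iPr)2 (4.2 equiv), THF, −78 °C; then 2, −78 → −20 °C; 1 M HCl
Reagents that add atoms: none
Why: crossed Claisen condensation of the lithium enolate of 3 with the methyl ester, in which the lithium alkoxide of 2 protects against β-elimination and the product is stored as its enolate, so C6' is not touched.

Step 3
Reactants: 4 tert-butyl (R)-5-hydroxy-3-oxotetradecanoate
Product: 6 tert-butyl (3R,5R)-3,5-dihydroxytetradecanoate, via diethylboron chelate 5 (not isolated)
Conditions: Et2BOMe (1.1 equiv), THF/MeOH 4:1, −78 °C; NaBH4 (1.2 equiv), −78 °C; AcOH; co-evaporation with MeOH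
Reagents that add atoms: methoxydiethylborane Et2BOMe, CCB(CC)OC (its Et2B group is found only in intermediate 5)
Why: Narasaka–Prasad reduction, in which chelate 5 locks hydroxyl and ketone in a six-membered half-chair and external hydride adds axially, which should give the 1,3-syn diol and so set C4'.

Step 4
Reactants: 6 tert-butyl (3R,5R)-3,5-dihydroxytetradecanoate
Product: 7 tert-butyl (3R,5R)-3,5-bis(benzyloxy)tetradecanoate
Conditions: 2-benzyloxy-1-methylpyridinium triflate (4 equiv), MgO (4 equiv), PhCF3, 85 °C
Reagents that add atoms: 2-benzyloxy-1-methylpyridinium triflate, C[n+]1ccccc1OCc1ccccc1.[O-]S(=O)(=O)C(F)(F)F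
Why: thermal benzyl transfer from the pyridinium salt under neutral, MgO-buffered conditions (a Williamson-type O-benzylation without base), which avoids the retro-aldol and β-elimination of a basic benzylation and the ester loss or lactonization of an acidic one; no stereocentre is touched.

Step 5
Reactants: 7 tert-butyl (3R,5R)-3,5-bis(benzyloxy)tetradecanoate
Product: 8 (3R,5R)-3,5-bis(benzyloxy)tetradecanal
Conditions: (i-Bu)2AlH (1.2 equiv), toluene, −78 °C; MeOH; aq. potassium sodium tartrate
Reagents that add atoms: none
Why: partial reduction of an ester with (i-Bu)2AlH, in which the bulky, β-alkoxy-chelated aluminium hemiacetal should survive at −78 °C and collapse to the aldehyde only on work-up.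

Step 6
Reactants: 8 (3R,5R)-3,5-bis(benzyloxy)tetradecanal; 9 allyltrimethylsilane
Product: 10 (4R,6S,8R)-6,8-bis(benzyloxy)heptadec-1-en-4-ol
Conditions: TiCl4 (1.1 equiv), CH2Cl2, −78 °C; then 9 (2 equiv), −78 °C; H2O
Reagents that add atoms: none
Why: Hosomi–Sakurai allylation under chelation control, in which TiCl4 bridges the aldehyde oxygen and the C4' benzyloxy oxygen in a six-membered chelate and the allylsilane attacks the face away from the C4' substituent, which should set C2' 1,3-anti to C4'.

Step 7
Reactants: 10 (4R,6S,8R)-6,8-bis(benzyloxy)heptadec-1-en-4-ol; 11 chloroacetaldehyde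
Product: 13 (2R,4R,6S)-2-[(2R,4R)-2,4-bis(benzyloxy)tridecyl]-6-(chloromethyl)oxan-4-ol (all-cis), via oxanyl trifluoroacetate 12 (not isolated)
Conditions: 11 (anhydrous, 3 equiv), CF3CO2H (15 equiv), CH2Cl2, 0 °C → rt; evaporate; K2CO3 (0.3 equiv), MeOH, rt
Reagents that add atoms: trifluoroacetic acid, OC(=O)C(F)(F)F (CF3CO2 group in 12; one of its oxygen atoms stays on C6 in 13)
Why: In trifluoroacetic acid the C2'–OH of 10 should condense with 11 to the (E)-oxocarbenium ion O2'=C4, whose C4 is attacked by the terminal alkene carbon C5 through a chair transition state; this closes the temporary oxane at C4–C5 and leaves a cation at C6 that trifluoroacetate captures, so three components (10, 11, trifluoroacetate) are joined in one operation, and brief methanolysis of 12 frees the C6–OH. The closest known reaction type is the acid-mediated Prins cyclization of homoallylic alcohols with aliphatic aldehydes to all-cis 2,6-disubstituted oxan-4-ols. The one ring closed is the six-membered oxane (O2', C4, C5, C6, C1', C2'), by a 6-endo-trig attack of the C5=C6 alkene on the oxocarbenium carbon. The new C6 stereocentre is controlled by C2': with the C2' side chain and the CH2Cl group equatorial in the chair the nucleophile enters C6 equatorially, which is the 1,3-anti relation of O–C6 and O–C2' of the target, while the cis C4 stereocentre is temporary and is erased in step 8. The step needs all-equatorial diastereoselection and freedom from allyl scrambling: the first follows from the chair with the existing equatorial C2' substituent, the second from the absence of water and from the fact that both oxocarbenium ions linked by 2-oxonia-Cope rearrangement cyclize to the same oxane; the benzyl ethers are inert to the acid.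

Step 8
Reactants: 13 (2R,4R,6S)-2-[(2R,4R)-2,4-bis(benzyloxy)tridecyl]-6-(chloromethyl)oxan-4-ol
Product: 15 (4S,6R,8S,10R)-8,10-bis(benzyloxy)nonadec-1-yne-4,6-diol, via ring-opened chloroalkene 14 (not isolated)
Conditions: NaNH2 (6 equiv), liq. NH3/THF, −33 °C; NH4Cl
Reagents that add atoms: none
Why: amide-induced fragmentation of a 2-(chloromethyl) cyclic ether to an alkynol, in which β-elimination expels the ring alkoxide O2' to give 14 and a second dehydrochlorination gives the sodium acetylide as the stable end point; this should cut the temporary O2'–C4 bond, erase the C4 stereocentre and leave C6 and C2' untouched.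

Step 9
Reactants: 15 (4S,6R,8S,10R)-8,10-bis(benzyloxy)nonadec-1-yne-4,6-diol; 16 carbon dioxide
Product: 17 (5S,7R,9S,11R)-9,11-bis(benzyloxy)-5,7-dihydroxyicos-2-ynoic acid
Conditions: n-BuLi (3.2 equiv), THF, −78 → −20 °C; 16 (dry gas), −78 °C → rt; 1 M HCl to pH 2, 0 °C
Reagents that add atoms: none
Why: carboxylation of a lithium acetylide in the presence of lithium alkoxides (as in the classical parasorbic acid synthesis), where the lithium alkynoate formed is no Michael acceptor for the free alkoxides and the alkyl carbonates formed on oxygen revert on acidification.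

Step 10
Reactants: 17 (5S,7R,9S,11R)-9,11-bis(benzyloxy)-5,7-dihydroxyicos-2-ynoic acid
Product: 19 (6S)-6-[(2S,4S,6R)-4,6-bis(benzyloxy)-2-hydroxypentadecyl]-5,6-dihydro-2H-pyran-2-one, via (Z)-hydroxy acid 18 (not isolated)
Conditions: H2 (1 atm), Pd/CaCO3 poisoned with Pb(OAc)2 (Lindlar catalyst), quinoline, EtOAc, rt; filter; PPTS (cat.), CH2Cl2, rt
Reagents that add atoms: none
Why: Lindlar semi-hydrogenation should give the (Z)-enoic acid 18 by syn addition of hydrogen, and its cis geometry places the C6–OH next to the carboxyl for acid-catalysed lactonization to the six-membered ring, whereas the C2'–OH would need an eight-membered ring.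

Step 11
Reactants: 19 (6S)-6-[(2S,4S,6R)-4,6-bis(benzyloxy)-2-hydroxypentadecyl]-5,6-dihydro-2H-pyran-2-one
Product: 20 (6S)-6-[(2S,4R,6R)-2,4,6-trihydroxypentadecyl]-5,6-dihydro-2H-pyran-2-one
Conditions: BCl3 (6 equiv), CH2Cl2, −78 → −20 °C; MeOH
Reagents that add atoms: none
Why: Lewis-acid cleavage of benzyl ethers with BCl3 at low temperature, a debenzylation that should spare the enoate lactone (which hydrogenolysis would reduce) and touches no stereocentre.

## Compound list

1 | methyl 3-oxododecanoate | CCCCCCCCCC(=O)CC(=O)OC | starting material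
2 | methyl (R)-3-hydroxydodecanoate | CCCCCCCCC[C@@H](O)CC(=O)OC | intermediate
3 | tert-butyl acetate | CC(=O)OC(C)(C)C | starting material
4 | tert-butyl (R)-5-hydroxy-3-oxotetradecanoate | CCCCCCCCC[C@@H](O)CC(=O)CC(=O)OC(C)(C)C | intermediate
5 | tert-butyl (R)-5-[(diethylboranyl)oxy]-3-oxotetradecanoate (boron chelated by the ketone oxygen; not isolated) | CCCCCCCCC[C@@H](OB(CC)CC)CC(=O)CC(=O)OC(C)(C)C | intermediate
6 | tert-butyl (3R,5R)-3,5-dihydroxytetradecanoate | CCCCCCCCC[C@@H](O)C[C@@H](O)CC(=O)OC(C)(C)C | intermediate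
7 | tert-butyl (3R,5R)-3,5-bis(benzyloxy)tetradecanoate | CCCCCCCCC[C@@H](OCc1ccccc1)C[C@@H](OCc1ccccc1)CC(=O)OC(C)(C)C | intermediate
8 | (3R,5R)-3,5-bis(benzyloxy)tetradecanal | CCCCCCCCC[C@@H](OCc1ccccc1)C[C@@H](OCc1ccccc1)CC=O | intermediate
9 | allyltrimethylsilane | C=CC[Si](C)(C)C | starting material
10 | (4R,6S,8R)-6,8-bis(benzyloxy)heptadec-1-en-4-ol | CCCCCCCCC[C@@H](OCc1ccccc1)C[C@@H](OCc1ccccc1)C[C@H](O)CC=C | intermediate
11 | chloroacetaldehyde | ClCC=O | starting material
12 | (2S,4R,6S)-2-[(2R,4R)-2,4-bis(benzyloxy)tridecyl]-6-(chloromethyl)oxan-4-yl trifluoroacetate (all-cis, same spatial arrangement as 13; not isolated) | CCCCCCCCC[C@@H](OCc1ccccc1)C[C@@H](OCc1ccccc1)C[C@H]1C[C@@H](OC(=O)C(F)(F)F)C[C@@H](CCl)O1 | intermediate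
13 | (2R,4R,6S)-2-[(2R,4R)-2,4-bis(benzyloxy)tridecyl]-6-(chloromethyl)oxan-4-ol (all-cis) | CCCCCCCCC[C@@H](OCc1ccccc1)C[C@@H](OCc1ccccc1)C[C@H]1C[C@@H](O)C[C@@H](CCl)O1 | intermediate
14 | (4S,6R,8S,10R)-8,10-bis(benzyloxy)-1-chlorononadec-1-ene-4,6-diol (E/Z mixture, present as its disodium alkoxide; not isolated) | CCCCCCCCC[C@@H](OCc1ccccc1)C[C@@H](OCc1ccccc1)C[C@H](O)C[C@@H](O)CC=CCl | intermediate
15 | (4S,6R,8S,10R)-8,10-bis(benzyloxy)nonadec-1-yne-4,6-diol | CCCCCCCCC[C@@H](OCc1ccccc1)C[C@@H](OCc1ccccc1)C[C@H](O)C[C@@H](O)CC#C | intermediate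
16 | carbon dioxide | O=C=O | starting material
17 | (5S,7R,9S,11R)-9,11-bis(benzyloxy)-5,7-dihydroxyicos-2-ynoic acid | CCCCCCCCC[C@@H](OCc1ccccc1)C[C@@H](OCc1ccccc1)C[C@H](O)C[C@@H](O)CC#CC(=O)O | intermediate
18 | (2Z,5S,7R,9S,11R)-9,11-bis(benzyloxy)-5,7-dihydroxyicos-2-enoic acid (not isolated) | CCCCCCCCC[C@@H](OCc1ccccc1)C[C@@H](OCc1ccccc1)C[C@H](O)C[C@@H](O)C/C=C\C(=O)O | intermediate
19 | (6S)-6-[(2S,4S,6R)-4,6-bis(benzyloxy)-2-hydroxypentadecyl]-5,6-dihydro-2H-pyran-2-one | CCCCCCCCC[C@@H](OCc1ccccc1)C[C@@H](OCc1ccccc1)C[C@H](O)C[C@@H]1CC=CC(=O)O1 | intermediate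
20 | (6S)-6-[(2S,4R,6R)-2,4,6-trihydroxypentadecyl]-5,6-dihydro-2H-pyran-2-one | CCCCCCCCC[C@@H](O)C[C@@H](O)C[C@H](O)C[C@@H]1CC=CC(=O)O1 | target

## Step count and risks

Total step count: 11. Longest linear sequence: 11 steps (1 → 20); compounds 3, 9, 11 and 16 enter as commercial partners.

**Step 7 (Prins cyclization).** What may go wrong: acid-induced oligomerization of chloroacetaldehyde and slow formation of its electron-poor oxocarbenium ion; allyl transfer by 2-oxonia-Cope rearrangement followed by hydrolytic exchange, which would erode stereochemical purity and give symmetrical oxanes; interception of the oxocarbenium ion by the C4' benzyloxy oxygen.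
Fallback (segment-coupling Prins from an α-acetoxy ether, with no free aldehyde or water): setting out from 10, esterification with chloroacetyl chloride (pyridine, CH2Cl2, 0 °C) should give the chloroacetate ester F1. Reduction with (i-Bu)2AlH at −78 °C and trapping of the aluminium hemiacetal in the same flask with Ac2O, pyridine and DMAP should give the α-acetoxy ether F2. BF3·OEt2 and AcOH in hexane at 0 °C should ionize it to the same oxocarbenium ion and give the all-cis 4-acetoxy oxane F3. Methanolysis (K2CO3, MeOH) comes back to the route at 13.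

**Step 8 (amide fragmentation).** What may go wrong: stalling after the first elimination, competing dehydrochlorination toward an exocyclic enol ether that does not fragment, or precipitation of the polyanion in ammonia.
Fallback (reductive ring opening and ring-closing metathesis): setting out from 13, Finkelstein exchange (NaI, 2-butanone, reflux) should give the iodomethyl oxane F4. Acryloyl chloride and Et3N (CH2Cl2, 0 °C) should give the acrylate F5. Zn dust in refluxing EtOH (Boord-type reductive β-elimination) should give the ring-opened acrylate diene F6. Ring-closing metathesis with the second-generation Grubbs catalyst RuCl2(=CHPh)(H2IMes)(PCy3) in CH2Cl2 at 40 °C should close the lactone and come back to the route at 19. Here C3 is supplied by the acrylate and the Prins step is unchanged.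

**Step 11 (debenzylation).** What may go wrong: Lewis-acid-induced dehydration in the 1,3-polyol array, conjugate addition of chloride to the enoate, or incomplete cleavage of the second benzyl ether.
Fallback (debenzylation before the enoate exists, then silyl protection): setting out from 15, NaNH2 (3.3 equiv) in liq. NH3/THF forms the acetylide dialkoxide, and Na metal in the same flask (Birch-type cleavage; the acetylide is not reduced) should give the alkyne tetraol F7. TESOTf and 2,6-lutidine should give the tetrakis(triethylsilyl) ether F8. n-BuLi then ClCO2Me (THF, −78 °C) should give the methyl ynoate F9. Lindlar semi-hydrogenation should give the (Z)-enoate F10. HF·pyridine in THF should remove the four silyl groups, whereupon the freed C6–OH lactonizes, and the sequence comes back to the route at 20.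

Further compounds
F1 | step 7 | chloroacetate ester of 10 | CCCCCCCCC[C@@H](OCc1ccccc1)C[C@@H](OCc1ccccc1)C[C@H](OC(=O)CCl)CC=C
F2 | step 7 | 1-acetoxy-2-chloroethyl ether of 10 (both acetal epimers) | CCCCCCCCC[C@@H](OCc1ccccc1)C[C@@H](OCc1ccccc1)C[C@H](OC(CCl)OC(C)=O)CC=C
F3 | step 7 | all-cis 4-O-acetyl derivative of 13 | CCCCCCCCC[C@@H](OCc1ccccc1)C[C@@H](OCc1ccccc1)C[C@H]1C[C@@H](OC(C)=O)C[C@@H](CCl)O1
F4 | step 8 | iodomethyl analogue of 13 (Cl replaced by I) | CCCCCCCCC[C@@H](OCc1ccccc1)C[C@@H](OCc1ccccc1)C[C@H]1C[C@@H](O)C[C@@H](CI)O1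
F5 | step 8 | acrylate ester of F4 | CCCCCCCCC[C@@H](OCc1ccccc1)C[C@@H](OCc1ccccc1)C[C@H]1C[C@@H](OC(=O)C=C)C[C@@H](CI)O1
F6 | step 8 | 8,10-bis(benzyloxy)-6-hydroxynonadec-1-en-4-yl acrylate (ring-opened diene, stereocentres as in 15) | CCCCCCCCC[C@@H](OCc1ccccc1)C[C@@H](OCc1ccccc1)C[C@H](O)C[C@@H](OC(=O)C=C)CC=C
F7 | step 11 | (4S,6R,8R,10R)-nonadec-1-yne-4,6,8,10-tetraol | CCCCCCCCC[C@@H](O)C[C@@H](O)C[C@H](O)C[C@@H](O)CC#C
F8 | step 11 | tetrakis(triethylsilyl) ether of F7 | CCCCCCCCC[C@@H](O[Si](CC)(CC)CC)C[C@@H](O[Si](CC)(CC)CC)C[C@H](O[Si](CC)(CC)CC)C[C@@H](O[Si](CC)(CC)CC)CC#C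
F9 | step 11 | methyl 5,7,9,11-tetrakis(triethylsilyloxy)icos-2-ynoate (stereocentres as in F7) | CCCCCCCCC[C@@H](O[Si](CC)(CC)CC)C[C@@H](O[Si](CC)(CC)CC)C[C@H](O[Si](CC)(CC)CC)C[C@@H](O[Si](CC)(CC)CC)CC#CC(=O)OC
F10 | step 11 | methyl (Z)-5,7,9,11-tetrakis(triethylsilyloxy)icos-2-enoate (stereocentres as in F7) | CCCCCCCCC[C@@H](O[Si](CC)(CC)CC)C[C@@H](O[Si](CC)(CC)CC)C[C@H](O[Si](CC)(CC)CC)C[C@@H](O[Si](CC)(CC)CC)C/C=C\C(=O)OC
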